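(All constants are invented, and the outcome is calculated.)

**One equilibrium.** A reversible step left to itself ends with product and reactant in the ratio of its equilibrium constant, so starting material passing into target, with constant 1.7 at 50 °C, ends with 1.7 parts of target per part of starting material. The flasks and the questions are these.

the same everywhere: starting material 20 mM; free catalyst 3.0 mM; time 3.0 d
- east: temperature 65 °C
- north: temperature 80 °C
- west: temperature 50 °C

- the flask with the highest amount of target, in percent of the starting material charged ("all alike" if they lie within 1.5 percentage points) (east / north / west / all alike)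
- final target, as a percentage of the starting material charged, in east
- final target, as a percentage of the starting material charged, in north
- final target, as a percentage of the starting material charged, in west

- at 50 °C the constants are as listed, elsewhere as the activation energies and enthalpies make them

    starting material ⇌ target (K1 = 1.7, k1 = 0.0026 min⁻¹, Ea1 = 98.0 kJ mol⁻¹, ΔH1 = 11.0 kJ mol⁻¹)
    free catalyst ⇌ dormant form (K2 = 12, k2 = 6.8 × 10⁻⁴ min⁻¹, Ea2 = 117 kJ mol⁻¹, ΔH2 = −56.0 kJ mol⁻¹)
    isomer of the product + free catalyst ⇌ starting material + free catalyst, rate k3*[free catalyst]*[isomer of the product] forward; the back reaction follows from the equilibrium constant (k3 = 12 M⁻¹ min⁻¹, Ea3 = 69.0 kJ mol⁻¹)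
    target ⇌ isomer of the product (K4 = 1.0, k4 = 0.0047 min⁻¹, Ea4 = 114 kJ mol⁻¹, ΔH4 = −58.0 kJ mol⁻¹)
    starting material + free catalyst → spent catalyst (k5 = 0.19 M⁻¹ min⁻¹, Ea5 = 53.0 kJ mol⁻¹)
    (constants at 50 °C)

**The pool.** Target passes on to isomer of the product, with constant 1.0 at 50 °C. Let Ka and Kb be these constants at the flask's absolute temperature T: one part of starting material then stands beside Ka parts of target and Ka·Kb parts of isomer. The target share φ, which is Ka divided by the sum of those parts, is the quantity to carry. Warming multiplies each constant by the exponential of ΔH/R times (reciprocal Tref minus reciprocal T), with ΔH the step's enthalpy, R the gas constant and Tref the reference temperature. With 11.0 kJ mol⁻¹ and −58.0 kJ mol⁻¹, east at 65 °C has Ka = 2.04, Kb = 0.384 and φ = 53.4 %. North at 80 °C has φ = 63.5 %, and west at 50 °C, where the listed constants stand, has φ = 38.6 %.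

**Approach.** In west, the pool's first step by itself relaxes with half-life ln(2) over the sum of its forward and back constants, 2.80 h, and the second step with 1.23 h, so the pool in west comes to equilibrium well within the run, and 98.0 kJ mol⁻¹ and 114 kJ mol⁻¹ speed these steps in the warmer flasks.

**The loss.** Starting material also reacts with free catalyst to give spent catalyst, one for one, so this loss is capped by the catalyst charged, 3.0 mM being less than the 20 mM of starting material. Taking the whole catalyst as spent, target is φ times the remaining fraction of the charge: 45.3 % in east, 54.0 % in north and 32.8 % in west, so the reckoning names north.

**The result.** The forecast gave 46.5 % in east, 54 % in north and 34.5 % in west and named north, reasoning that the equilibria “favour target increasingly as it gets hotter”, and it stands above this reckoning in east. The simulation gives 47.0 % in east, 54.0 % in north and 35.1 % in west, with north highest.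

**The comparison.** In east at 0.00333 d, starting material has a half-life of 0.88 h by its forward passing into target, shorter than the 0.37 d by its passing into spent catalyst. At 3.00 d the target in east reads 53.4 % of the pool beside φ of 53.4 %, while spent catalyst has reached 79.9 % of the catalyst charged, which leaves the pool at 88.0 % of the charge where the reckoning took 85.0 %.

**A colder repeat.** For the repeat of east at 40 °C, the same reckoning gives Ka = 1.49, Kb = 1.99 and φ = 27.3 %, hence 23.2 % of target with the whole catalyst spent, and more isomer than target. That flask ends with 24.8 % of target and 49.3 % of isomer of the product.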